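A direct plan would oxygenate 2,6-dimethoxytoluene A1 twice, by dibromination, double borylation and boronate oxidation, to give 4,6-dimethoxy-5-methylbenzene-1,3-diol A2.
It would then unmask the hydroxyquinone A3 by oxidative demethylation and would join two molecules of A3 to tetradecanedial A4 by a double reductive alkylation at the one free ring carbon.
Its weakest steps would be these three.
The arene oxygenation would spend three operations to add two hydroxyl groups and no carbon.
The oxidative demethylation would send an air-sensitive, electron-rich diol through a cationic intermediate, with over-oxidation as the ready loss.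
The late double reductive alkylation would have to succeed at both ends of a labile dialdehyde on the finished hydroxyquinone, while the hydride donor could reduce the quinone and each quinone methide could be caught by a second hydroxyquinone.

**Plan of the new route**
Quinone numbering: C1(=O), C2(OH), C3(chain), C4(=O), C5(OMe), C6(Me). In each ring the segment C4–C3–C2–C1 carries the oxygen pattern of squaric acid with one oxygen replaced by the chain; this, and the twofold symmetry of the fourteen-carbon tether, make the key step possible.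
The retrosynthesis cuts the C4–C5 bond (key step) and the C1–C6 bond of each ring, leaving a cyclobutenedione and a 1-methoxypropen-2-yl anion; it then cuts both C3–CH2 bonds, leaving di-tert-butyl squarate and a di-Grignard reagent.
Ring order: the two four-membered rings are bought and tied to the chain first; both six-membered rings arise last and together, by thermal ring expansion at the two chain ends.
No arene is oxygenated, no ether is cleaved oxidatively and no carbon–carbon bond is made to a finished quinone; after the key step only two tert-butyl groups are removed by acid.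

Key step: step 4

Remark: 1-methoxyprop-1-ene 7 is assumed to be available as its commercial E/Z mixture; this alkene geometry is lost when the ring becomes aromatic and is left undefined. The target is achiral; the carbinol and ring stereocentres of 4, 5, 11 and 13 are uncontrolled and transient.

**Route**

Step 1
Reactants: 1 1,14-dibromotetradecane; 2 3,4-di-tert-butoxycyclobut-3-ene-1,2-dione (di-tert-butyl squarate, 2.6 equiv)
Product: 6 4,4'-(tetradecane-1,14-diyl)bis(3-tert-butoxycyclobut-3-ene-1,2-dione), via tetradecane-1,14-diylbis(magnesium bromide) 3 (not isolated), via bis(bromomagnesium alkoxide) adduct 4 (not isolated), via bis(trifluoroacetate) 5 (not isolated)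
Conditions: Mg turnings (2.5 equiv), THF, 45 °C; cannulate into 2, THF, –78 °C, 1 h; (CF3CO)2O (2.6 equiv), –78 °C, 20 min; cold aq NaHCO3
Reagents that add atoms: none
Why: Each Grignard terminus should add 1,2 to a carbonyl of the squarate ester (inverse addition into excess 2 suppresses a second addition), and trifluoroacetylation lets the tertiary alkoxide ionize to an alkoxy-stabilised cyclobutenyl cation that loses the tert-butyl group from the oxygen on the carbon next to the remaining carbonyl, the established squarate-ester route to 3-alkoxy-4-alkylcyclobutenediones.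

Step 2
Reactants: 7 1-methoxyprop-1-ene (E/Z mixture)
Product: 9 2-bromo-1-methoxyprop-1-ene (E/Z mixture), via 1,2-dibromo-1-methoxypropane 8 (not isolated)
Conditions: Br2 (1.0 equiv), CH2Cl2, –78 °C; evaporate cold; PhNEt2 (1.3 equiv), 90 °C, distil from the salt
Reagents that add atoms: bromine, BrBr
Why: Bromine addition gives the α-bromo ether 8, whose oxygen-activated C1–Br bond ionizes to an oxocarbenium ion that loses the C2 proton (E1 dehydrobromination), so the remaining bromine sits on the methyl-bearing carbon, as in the standard preparation of 1-bromo-2-ethoxyethene from ethyl vinyl ether.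

Step 3
Reactants: 9 2-bromo-1-methoxyprop-1-ene (2.6 equiv); 6 4,4'-(tetradecane-1,14-diyl)bis(3-tert-butoxycyclobut-3-ene-1,2-dione) (1.0 equiv)
Product: 11 2,2'-(tetradecane-1,14-diyl)bis[3-tert-butoxy-4-hydroxy-4-(1-methoxyprop-1-en-2-yl)cyclobut-2-en-1-one], via (1-methoxyprop-1-en-2-yl)lithium 10 (not isolated)
Conditions: 9, t-BuLi (5.2 equiv), Et2O, –78 °C, 30 min; transfer into 6, THF, –78 °C, 1 h; sat. aq NH4Cl at –78 °C; filter through Et3N-washed silica
Reagents that add atoms: none
Why: Bromine–lithium exchange gives a β-alkoxy alkenyllithium (of the 2-ethoxyvinyllithium type), which should add 1,2 to the carbonyl next to the tert-butoxy-bearing carbon, because the other carbonyl is deactivated as part of the vinylogous ester tBuO–C=C–C=O (the known regiochemistry of organolithium addition to 3-alkoxy-4-alkylcyclobutenediones); this puts the future C6 next to the future C1, and the two carbinol stereocentres form without control and disappear in step 4.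

Step 4
Reactants: 11 2,2'-(tetradecane-1,14-diyl)bis[3-tert-butoxy-4-hydroxy-4-(1-methoxyprop-1-en-2-yl)cyclobut-2-en-1-one]
Product: 15 3,3'-(tetradecane-1,14-diyl)bis(2-tert-butoxy-5-methoxy-6-methylcyclohexa-2,5-diene-1,4-dione), via bis(dienylketene) 12 (not isolated), via bis(cyclohexa-2,4-dienone) 13 (not isolated), via bis(hydroquinone) 14 (not isolated)
Conditions: PhMe (0.01 M), 110 °C, N2, 2 h; cool to rt; Ag2O (4 equiv), K2CO3, 1 h; filter
Reagents that add atoms: none
Why: Heating should open each 4-hydroxycyclobutenone by conrotatory 4π electrocyclic cleavage of the C(=O)–C(OH) bond, the hydroxyl turning outward and the methoxypropenyl group inward, to give dienylketene 12 in which the ketene carbon faces the CH(OMe) terminus. Disrotatory 6π electrocyclization then joins these two carbons (the C4–C5 bond of the quinone) and closes each six-membered carbocycle as cyclohexa-2,4-dienone 13, which enolizes to the aromatic hydroquinone 14, and Ag2O dehydrogenates 14 to the quinone. The closest known reaction type is the thermal ring expansion of 4-alkenyl-4-hydroxycyclobutenones to hydroquinones (alkenyl variant of the Moore rearrangement) followed by the usual oxidation. No stereocentre survives: the carbinol carbons become C1=O and the only new sp3 carbon, the CH(OMe) carbon of 13 that is the future C5 of the quinone, becomes aromatic, so all diastereomers and both alkene geometries of 11 converge. The step needs regiocontrol, outward rotation of the hydroxyl group and clean reaction at both ends: the regiochemistry is fixed by connectivity (the ketene carbon is bonded to the chain-bearing carbon, so the chain ends between C2–O and C4=O and the methyl next to C1), the donor hydroxyl secures the torquoselectivity, and fourteen methylene groups insulate the two ends so that each reacts as an independent unimolecular event. High dilution should keep a ketene from being trapped by a hydroxyl group of another molecule, and the neutral medium should spare the tert-butyl ethers.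

Step 5
Reactants: 15 3,3'-(tetradecane-1,14-diyl)bis(2-tert-butoxy-5-methoxy-6-methylcyclohexa-2,5-diene-1,4-dione)
Product: 16 3,3'-(tetradecane-1,14-diyl)bis(2-hydroxy-5-methoxy-6-methylcyclohexa-2,5-diene-1,4-dione)
Conditions: CF3CO2H/CH2Cl2 (1:4), 0 °C → rt, 1 h; evaporate
Reagents that add atoms: none
Why: Protonation of the vinylogous tert-butyl ester and loss of the tert-butyl cation as 2-methylpropene (E1 cleavage of a tert-butyl ether) should free both hydroxyquinones, while the methyl vinylogous esters cannot ionize and stay untouched in the absence of water.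

**Compound list**

1 | 1,14-dibromotetradecane | BrCCCCCCCCCCCCCCBr | starting material
2 | 3,4-di-tert-butoxycyclobut-3-ene-1,2-dione (di-tert-butyl squarate) | CC(C)(C)OC1=C(OC(C)(C)C)C(=O)C1=O | starting material
3 | tetradecane-1,14-diylbis(magnesium bromide) | Br[Mg]CCCCCCCCCCCCCC[Mg]Br | intermediate
4 | 4,4'-(tetradecane-1,14-diyl)bis(2,3-di-tert-butoxy-4-hydroxycyclobut-2-en-1-one), bis(bromomagnesium alkoxide), mixture of diastereomers | CC(C)(C)OC1=C(OC(C)(C)C)C(O[Mg]Br)(CCCCCCCCCCCCCCC2(O[Mg]Br)C(OC(C)(C)C)=C(OC(C)(C)C)C2=O)C1=O | intermediate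
5 | 4,4'-(tetradecane-1,14-diyl)bis[2,3-di-tert-butoxy-4-(trifluoroacetoxy)cyclobut-2-en-1-one], mixture of diastereomers | CC(C)(C)OC1=C(OC(C)(C)C)C(OC(=O)C(F)(F)F)(CCCCCCCCCCCCCCC2(OC(=O)C(F)(F)F)C(OC(C)(C)C)=C(OC(C)(C)C)C2=O)C1=O | intermediate
6 | 4,4'-(tetradecane-1,14-diyl)bis(3-tert-butoxycyclobut-3-ene-1,2-dione) | CC(C)(C)OC1=C(CCCCCCCCCCCCCCC2=C(OC(C)(C)C)C(=O)C2=O)C(=O)C1=O | intermediate
7 | 1-methoxyprop-1-ene (E/Z mixture) | COC=CC | starting material
8 | 1,2-dibromo-1-methoxypropane (mixture of diastereomers) | COC(Br)C(C)Br | intermediate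
9 | 2-bromo-1-methoxyprop-1-ene (E/Z mixture) | COC=C(C)Br | intermediate
10 | (1-methoxyprop-1-en-2-yl)lithium (E/Z mixture) | COC=C(C)[Li] | intermediate
11 | 2,2'-(tetradecane-1,14-diyl)bis[3-tert-butoxy-4-hydroxy-4-(1-methoxyprop-1-en-2-yl)cyclobut-2-en-1-one], mixture of diastereomers | COC=C(C)C1(O)C(OC(C)(C)C)=C(CCCCCCCCCCCCCCC2=C(OC(C)(C)C)C(O)(C(C)=COC)C2=O)C1=O | intermediate
12 | 2,17-bis(1-tert-butoxy-2-hydroxy-4-methoxy-3-methylbuta-1,3-dien-1-yl)octadeca-1,17-diene-1,18-dione (ketenyl and methoxypropenyl groups cis on the central C=C) | COC=C(C)/C(O)=C(OC(C)(C)C)\C(=C=O)CCCCCCCCCCCCCCC(=C=O)/C(OC(C)(C)C)=C(O)\C(C)=COC | intermediate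
13 | 2,2'-(tetradecane-1,14-diyl)bis(3-tert-butoxy-4-hydroxy-6-methoxy-5-methylcyclohexa-2,4-dien-1-one), C6 undefined | COC1C(C)=C(O)C(OC(C)(C)C)=C(CCCCCCCCCCCCCCC2=C(OC(C)(C)C)C(O)=C(C)C(OC)C2=O)C1=O | intermediate
14 | 2,2'-(tetradecane-1,14-diyl)bis(3-tert-butoxy-6-methoxy-5-methylbenzene-1,4-diol) | COc1c(C)c(O)c(OC(C)(C)C)c(CCCCCCCCCCCCCCc2c(O)c(OC)c(C)c(O)c2OC(C)(C)C)c1O | intermediate
15 | 3,3'-(tetradecane-1,14-diyl)bis(2-tert-butoxy-5-methoxy-6-methylcyclohexa-2,5-diene-1,4-dione) | COC1=C(C)C(=O)C(OC(C)(C)C)=C(CCCCCCCCCCCCCCC2=C(OC(C)(C)C)C(=O)C(C)=C(OC)C2=O)C1=O | intermediate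
16 | 3,3'-(tetradecane-1,14-diyl)bis(2-hydroxy-5-methoxy-6-methylcyclohexa-2,5-diene-1,4-dione), CNP0278640.0, achiral | COC1=C(C)C(=O)C(O)=C(CCCCCCCCCCCCCCC2=C(O)C(=O)C(C)=C(OC)C2=O)C1=O | target

**Count and risks**

Total steps: 5. Longest linear sequence: 4 (steps 1, 3, 4, 5); step 2 supplies the three-carbon unit.

Steps most likely to fail:

1. Step 3. The alkenyllithium could lose lithium methoxide by β-elimination before it adds, or it could deprotonate the ring-bound methylene of 6 instead of adding to the carbonyl. The fallback sets out from 6 and returns at 16. Lithium methoxyacetylide, made in the flask from 2-chloro-1,1-dimethoxyethane and LiNEt2 (3 equiv, THF), is far less basic and would add to the same carbonyl to give 2,2'-(tetradecane-1,14-diyl)bis[3-tert-butoxy-4-hydroxy-4-(methoxyethynyl)cyclobut-2-en-1-one] F1. Heating in toluene would bring about the alkynyl variant of the Moore rearrangement (ring opening, closure to a diradical, hydrogen transfer from O–H) and give directly 3,3'-(tetradecane-1,14-diyl)bis(2-tert-butoxy-5-methoxycyclohexa-2,5-diene-1,4-dione) F2, which lacks only the two C6 methyl groups. CF3CO2H would then give 3,3'-(tetradecane-1,14-diyl)bis(2-hydroxy-5-methoxycyclohexa-2,5-diene-1,4-dione) F3. Silver-catalysed decarboxylative radical methylation at the only ring C–H (AcOH, AgNO3 cat., (NH4)2S2O8, MeCN/H2O, 65 °C) would give 16.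

2. Step 4. A ketene could be captured by a hydroxyl group of another molecule, or the cyclohexadienone could lose methanol in competition with enolization; either event at one end would leave mixtures in which one ring is right and the other is not. The fallback sets out from 2, uses 10 from step 3, and returns at 14. The rings would be made one at a time on a half-chain monomer and the chain closed at its midpoint. Oct-7-enylmagnesium bromide (from commercial 8-bromooct-1-ene) and 2, then (CF3CO)2O, would give 3-tert-butoxy-4-(oct-7-en-1-yl)cyclobut-3-ene-1,2-dione F4. Alkenyllithium 10 would give 3-tert-butoxy-4-hydroxy-4-(1-methoxyprop-1-en-2-yl)-2-(oct-7-en-1-yl)cyclobut-2-en-1-one F5. Thermolysis and Ag2O would give the purifiable monomer 2-tert-butoxy-5-methoxy-6-methyl-3-(oct-7-en-1-yl)cyclohexa-2,5-diene-1,4-dione F6. Self-metathesis with the second-generation Grubbs catalyst, RuCl2(=CHPh)(PCy3)(H2IMes), would give 3,3'-(tetradec-7-ene-1,14-diyl)bis(2-tert-butoxy-5-methoxy-6-methylcyclohexa-2,5-diene-1,4-dione) F7. Hydrogen over Pd on carbon would saturate the alkene and reduce both quinones to bis(hydroquinone) 14, which Ag2O oxidizes to 15 as in step 4.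

3. Step 1. Wurtz-type coupling while the di-Grignard reagent forms, addition at one end only, or loss of the second tert-butyl group during the anhydride treatment would lower the supply of 6. The fallback sets out from 2 and returns at 6. Tetradeca-1,13-diyne, a catalogue compound, would be deprotonated at both ends with n-BuLi and added to 2 (THF, –78 °C), and (CF3CO)2O would give 4,4'-(tetradeca-1,13-diyne-1,14-diyl)bis(3-tert-butoxycyclobut-3-ene-1,2-dione) F8. Hydrogenation of the two alkynes (H2, Pd on carbon, EtOAc) would give 6. The bonds to the four-membered rings would then come from acetylides, which form cleanly at both ends, and the chain would reach its saturated state by reduction.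

**Further compounds**

F1 | step 3 | 2,2'-(tetradecane-1,14-diyl)bis[3-tert-butoxy-4-hydroxy-4-(methoxyethynyl)cyclobut-2-en-1-one] | COC#CC1(O)C(OC(C)(C)C)=C(CCCCCCCCCCCCCCC2=C(OC(C)(C)C)C(O)(C#COC)C2=O)C1=O
F2 | step 3 | 3,3'-(tetradecane-1,14-diyl)bis(2-tert-butoxy-5-methoxycyclohexa-2,5-diene-1,4-dione) | COC1=CC(=O)C(OC(C)(C)C)=C(CCCCCCCCCCCCCCC2=C(OC(C)(C)C)C(=O)C=C(OC)C2=O)C1=O
F3 | step 3 | 3,3'-(tetradecane-1,14-diyl)bis(2-hydroxy-5-methoxycyclohexa-2,5-diene-1,4-dione) | COC1=CC(=O)C(O)=C(CCCCCCCCCCCCCCC2=C(O)C(=O)C=C(OC)C2=O)C1=O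
F4 | step 4 | 3-tert-butoxy-4-(oct-7-en-1-yl)cyclobut-3-ene-1,2-dione | C=CCCCCCCC1=C(OC(C)(C)C)C(=O)C1=O
F5 | step 4 | 3-tert-butoxy-4-hydroxy-4-(1-methoxyprop-1-en-2-yl)-2-(oct-7-en-1-yl)cyclobut-2-en-1-one | C=CCCCCCCC1=C(OC(C)(C)C)C(O)(C(C)=COC)C1=O
F6 | step 4 | 2-tert-butoxy-5-methoxy-6-methyl-3-(oct-7-en-1-yl)cyclohexa-2,5-diene-1,4-dione | COC1=C(C)C(=O)C(OC(C)(C)C)=C(CCCCCCC=C)C1=O
F7 | step 4 | 3,3'-(tetradec-7-ene-1,14-diyl)bis(2-tert-butoxy-5-methoxy-6-methylcyclohexa-2,5-diene-1,4-dione), E/Z mixture | COC1=C(C)C(=O)C(OC(C)(C)C)=C(CCCCCCC=CCCCCCCC2=C(OC(C)(C)C)C(=O)C(C)=C(OC)C2=O)C1=O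
F8 | step 1 | 4,4'-(tetradeca-1,13-diyne-1,14-diyl)bis(3-tert-butoxycyclobut-3-ene-1,2-dione) | CC(C)(C)OC1=C(C#CCCCCCCCCCCC#CC2=C(OC(C)(C)C)C(=O)C2=O)C(=O)C1=O
A1 | direct plan | 2,6-dimethoxytoluene | COc1cccc(OC)c1C
A2 | direct plan | 4,6-dimethoxy-5-methylbenzene-1,3-diol | COc1c(O)cc(O)c(OC)c1C
A3 | direct plan | 2-hydroxy-5-methoxy-6-methylcyclohexa-2,5-diene-1,4-dione | COC1=C(C)C(=O)C(O)=CC1=O
A4 | direct plan | tetradecanedial | O=CCCCCCCCCCCCCC=O
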